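(The readings were generated by integration on assumed constants; scatter was added.)

I began with the easy step of dividing one charge by another. The free monomer charged over the pre-initiator charged, R = 20.0, is the same in zeta and alpha. If each chain starts from one pre-initiator, the length is R·x/f, where x is the fraction of free monomer in chains and f the fraction of pre-initiator that has started chains.

the same everywhere: free monomer 15 mM; pre-initiator 0.75 mM
- spring: transfer agent 0.75 mM; run made earlier
- dusk: transfer agent 3 mM; run made earlier
- zeta: transfer agent 1.50 mM; time 12 h
- alpha: transfer agent 1.50 mM; time 50 h

- spring (time / h: monomer in chains / %, free monomer / %): 0.667: 0, 99.1; 2.00: 2.7, 97.6; 3.00: 5.6, 94.6; 5.00: 11.9, 87.5; 8.00: 23.6, 75.5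
- dusk (time / h: monomer in chains / %, free monomer / %): 0.500: 0.2, 99.7; 1.00: 1.2, 99.3; 2.00: 2.3, 97.3; 4.00: 6.6, 94.0; 8.00: 14.4, 85.8

(readings scatter by 0.3 percentage points)

- the average divides the monomer in chains by the number of chains begun, living and dead together
- the earlier runs do not show the number of chains; that part of a forecast is a guess

1. which of the two ends with the longer chains by the average number of monomer units in a chain (chains begun, living or dead) ("neither" if they lie within 10%) (zeta / alpha / neither)
2. average number of monomer units in a chain (chains begun, living or dead) at the end, zeta
3. average number of monomer units in a chain (chains begun, living or dead) at the end, alpha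

At 8.00 h, dusk, with 3 mM of transfer agent, held 14.4% in chains, less than the 23.6% in spring with 0.75 mM. I read this as degradative transfer: the agent ends chains without restarting them, so I counted chains against the pre-initiator, not the agent.

The agent in zeta, 1.50 mM, is the geometric mean of the two runs, so I took geometric means of their last readings and late slopes. That gave x = 29.5% at 12 h. The first round, with f = 1, gave a length of 5.89. Going round again with a guessed f of 0.5, since the spring rate was still rising, gave 11.8. With the same charges and 50 h, I expected alpha to be longer.

The forecast differed on the count, taking “at most 1.5 mM from the agent plus some from the initiator”. It gave 3.7 (2.2 to 6) for zeta, 6.3 (4.2 to 10) for alpha, and alpha as the longer.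

The flasks gave 10.2 for zeta and 12.8 for alpha, so alpha was longer.

    free monomer + initiator → living end + monomer in chains (k = 0.260 M⁻¹ s⁻¹)
    pre-initiator → initiator (k = 2.10 × 10⁻⁵ s⁻¹)
    living end + transfer agent → dead chain (kL = 0.0450 M⁻¹ s⁻¹)
    free monomer + living end → monomer in chains + living end, rate k4*[living end]*[free monomer] (k = 0.0640 M⁻¹ s⁻¹)

With 30.3% in chains and 40% of the pre-initiator left, taking f as the pre-initiator gone, R·x/f gives 10.1 for zeta. For the same flask read at 8.00 h, with 19.7% in chains and 55% left, it gives 8.76, and the flask gave 8.76. Alpha had nearly come to rest at 50 h, with 2.3% of its pre-initiator left and 0.0202 mM of living end. Ten times the time raises its monomer in chains from 62.7% to 65.3% and its length from 12.8 to 13.1.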